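**Retrosynthetic overview**
1. Target ⇐ acetylation of the 6-OH and deprotection ⇐ C11–O aryl ether (Mitsunobu with umbelliferone) ⇐ homoallylic alcohol 17 ⇐ hydroboration of a 7,9(11)-diene ⇐ methylenation and dehydrogenation of a C9 ketone.
2. The C9-keto decalin ⇐ one-flask three-component Michael–Michael–Dieckmann annulation of methyl isobutyrate (C3, C4 and both C4 methyls), enone 4 (ring B with C5 and C10) and methyl acrylate (C1, C2): C4–C5 and C10–C1 form first, then the C2–C3 bond closes ring A.
3. Enabling feature: in ring A the C3 carbonyl lies between the non-enolisable quaternary C4 and the C2 methylene, and the ring-fusion atoms C5 and C10 are β and α to C9 of ring B (the carbon that carries the CH2OAr arm). A carbonyl at C9 therefore makes C5 electrophilic and C10 nucleophilic, and the six ring-A atoms fall into three two-carbon units of alternating polarity.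
4. Ring order: ring B is bought as an enantiopure 4-silyloxycyclohexenone whose carbinol carbon becomes C6 and relays chirality C6 → C5 → C10 → C9; ring A is formed in the key step.

Key step: step 4

Assumption: enantiopure (R)-4-(tert-butyldimethylsilyloxy)cyclohex-2-en-1-one (1) is taken as a purchasable building block.
Numbering: bicyclic compounds are described with drimane numbering (ring A = C1–C5, C10; ring B = C5–C10; C11 on C9; methyls on C4, C4, C8, C10). In this numbering the target is 5S,6R,9R,10S.

Step 1
Reactants: 1 (R)-4-(tert-butyldimethylsilyloxy)cyclohex-2-en-1-one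
Product: 2 (R)-4-(tert-butyldimethylsilyloxy)-2-iodocyclohex-2-en-1-one
Conditions: I2, pyridine, CH2Cl2, 0 → 25 °C
Reagents that add atoms: iodine, II
Why: Johnson α-iodination of an enone (pyridine conjugate addition, iodination of the enolate, elimination) should leave the silyloxy stereocentre untouched.

Step 2
Reactants: 2 (R)-4-(tert-butyldimethylsilyloxy)-2-iodocyclohex-2-en-1-one
Product: 3 (R)-4-(tert-butyldimethylsilyloxy)-2-methylcyclohex-2-en-1-one
Conditions: Me4Sn, PdCl2(PhCN)2 (cat.), AsPh3, CuI, NMP, 80 °C
Reagents that add atoms: tetramethylstannane, C[Sn](C)(C)C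
Why: Stille cross-coupling of a 2-iodoenone with Me4Sn is a standard route to 2-methyl enones and touches no stereocentre.

Step 3
Reactants: 3 (R)-4-(tert-butyldimethylsilyloxy)-2-methylcyclohex-2-en-1-one
Product: 4 (4R)-4-(tert-butyldimethylsilyloxy)-2,6-dimethylcyclohex-2-en-1-one (both C6 epimers)
Conditions: LiN(iPr)2, THF, −78 °C; MeI, −78 → −20 °C
Reagents that add atoms: iodomethane, CI
Why: Kinetic α′-deprotonation and enolate alkylation should install the future C8 methyl; the new centre is formed as an epimer mixture that is of no consequence because this carbon becomes trigonal in step 7.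

Step 4
Reactants: 4 (4R)-4-(tert-butyldimethylsilyloxy)-2,6-dimethylcyclohex-2-en-1-one, 5 methyl isobutyrate, 6 methyl acrylate
Product: 10 trans-decalin β-keto ester (2-CO2CH3, 3-oxo drawn as the 3-enol, 6-OTBS, 9-oxo), via lithium ester enolate 7 (not isolated), via Michael adduct enolate 8 (not isolated), via ester enolate 9 (not isolated)
Conditions: LiN(iPr)2, 5, THF, −78 °C; 4, −78 → 0 °C; 6, −78 °C; KOtBu, −78 → 25 °C; aq NH4Cl
Reagents that add atoms: none
Why: The lithium enolate 7 adds to C5 of enone 4 (reversible 1,2-addition should drain into the 1,4-adduct on warming), the regiodefined tetrasubstituted enolate 8 adds through C10 to methyl acrylate, and the ester enolate 9 closes ring A by Dieckmann acylation of C2 on the C3 methyl ester with loss of methoxide, so that C4–C5, C10–C1 and C2–C3 form in one flask. The closest known reaction type is the Michael–Michael–ring-closure (MIMIRC) three-component annulation of an ester enolate, a cycloalkenone and an acrylate, i.e. conjugate addition, enolate trapping and Dieckmann condensation. Ring A closes in the 6-exo-trig mode (enolate carbon C2 on the ester carbonyl C3) through a chair-like array with both tethers equatorial on ring B. C5 is controlled by the C6 silyloxy group (the nucleophile enters anti to it, as in additions to 4-silyloxycyclohexenones) and C10 by the new bulky C5 substituent (the acrylate enters anti to it, the usual trans 2,3-dialkylation), which gives the trans ring fusion; C2 is lost in step 5 and C8 should equilibrate to the equatorial epimer under the alkoxide. The step needs 1,4- over 1,2-addition, which the α,α-disubstituted ester enolate under thermodynamic control should secure, and closure at C2–C3 rather than acylation by a C8 enolate: because C4 is quaternary the C3 ester cannot enolise, and only the C2 closure gives an enolisable β-keto ester, whose stabilised enolate is the thermodynamic sink under KOtBu, whereas β-diketones formed through C8 carry no acidic hydrogen and should revert by retro-Claisen cleavage.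

Step 5
Reactants: 10 trans-decalin β-keto ester
Product: 11 6-(tert-butyldimethylsilyloxy)-4,4,8,10-tetramethyl-trans-decalin-3,9-dione
Conditions: LiCl, DMSO, H2O, 150 °C
Reagents that add atoms: none
Why: Krapcho dealkoxycarbonylation (chloride demethylates the ester and the β-keto carboxylate loses CO2) should remove the activating group without touching the non-epimerisable C5 and C10 centres.

Step 6
Reactants: 11 6-(tert-butyldimethylsilyloxy)-4,4,8,10-tetramethyl-trans-decalin-3,9-dione
Product: 12 3,3-ethylenedioxy 9-ketone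
Conditions: (TMSOCH2)2, TMSOTf (cat.), CH2Cl2, −78 → −20 °C
Reagents that add atoms: 1,2-bis(trimethylsilyloxy)ethane, C[Si](C)(C)OCCO[Si](C)(C)C
Why: Noyori ketalisation should discriminate by steric access, since C3 has one quaternary neighbour whereas C9 lies between quaternary C10 and the methyl-bearing C8, and the silyl ether should survive catalytic TMSOTf at low temperature.

Step 7
Reactants: 12 3,3-ethylenedioxy 9-ketone
Product: 14 3,3-ethylenedioxy-6-(tert-butyldimethylsilyloxy) 7-en-9-one, via silyl enol ether 13 (not isolated)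
Conditions: LiN(iPr)2, TMSCl, THF, −78 → 0 °C; then Pd(OAc)2 (1 equiv), MeCN, 40 °C
Reagents that add atoms: none
Why: Saegusa–Ito oxidation: C8–H is the only α-hydrogen of the C9 ketone, so enolisation is regiodefined, and β-hydride elimination of the palladium enolate towards C7 should give the endocyclic conjugated enone.

Step 8
Reactants: 14 3,3-ethylenedioxy-6-(tert-butyldimethylsilyloxy) 7-en-9-one
Product: 15 7,9(11)-diene (exocyclic CH2 on C9)
Conditions: Cp2TiMe2, toluene, 75 °C, dark
Reagents that add atoms: dimethyltitanocene, C[Ti](C)(C1C=CC=C1)C1C=CC=C1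
Why: Petasis methylenation (a non-basic titanium carbene) should convert the hindered enone carbonyl into the methylene group without γ-deprotonation next to the silyloxy carbon.

Step 9
Reactants: 15 7,9(11)-diene
Product: 17 3,3-ethylenedioxy-6-(tert-butyldimethylsilyloxy)drim-7-en-11-ol, via alkylborane 16 (not isolated)
Conditions: 9-BBN, THF, 0 → 25 °C; then NaOH, H2O2, 0 °C
Reagents that add atoms: hydrogen peroxide, OO
Why: Hydroboration–oxidation: 9-BBN should add anti-Markovnikov to the terminal 1,1-disubstituted alkene only and deliver hydrogen to C9 from the face opposite the axial C10 methyl, which sets C9 with the CH2OH arm cis to that methyl.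

Step 10
Reactants: 17 3,3-ethylenedioxy-6-(tert-butyldimethylsilyloxy)drim-7-en-11-ol, 18 umbelliferone (7-hydroxycoumarin)
Product: 19 11-(2-oxo-2H-chromen-7-yloxy) ether of 17
Conditions: PPh3, DIAD, THF, 0 → 25 °C
Reagents that add atoms: none
Why: Mitsunobu etherification of a primary alcohol with an acidic phenol (pKa about 8) involves no stereocentre.

Step 11
Reactants: 19 11-(2-oxo-2H-chromen-7-yloxy) ether of 17
Product: 20 6-hydroxy-11-(2-oxo-2H-chromen-7-yloxy)drim-7-en-3-one
Conditions: 2 M aq HCl, THF, 25 °C
Reagents that add atoms: water, O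
Why: Dilute acid hydrolysis should remove the dioxolane and the silyl ether in one operation; C6 keeps its configuration as long as the allylic alcohol is not ionised.

Step 12
Reactants: 20 6-hydroxy-11-(2-oxo-2H-chromen-7-yloxy)drim-7-en-3-one
Product: 21 (5S,6R,9R,10S)-6-acetoxy-11-(2-oxo-2H-chromen-7-yloxy)drim-7-en-3-one (target)
Conditions: Ac2O, DMAP, pyridine, CH2Cl2, 25 °C
Reagents that add atoms: acetic anhydride, CC(=O)OC(C)=O
Why: DMAP-catalysed acylation of the secondary allylic alcohol proceeds with retention at C6.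

**Compound list**
1 | (R)-4-(tert-butyldimethylsilyloxy)cyclohex-2-en-1-one | CC(C)(C)[Si](C)(C)O[C@@H]1CCC(=O)C=C1 | starting material
2 | (R)-4-(tert-butyldimethylsilyloxy)-2-iodocyclohex-2-en-1-one | CC(C)(C)[Si](C)(C)O[C@@H]1CCC(=O)C(I)=C1 | intermediate
3 | (R)-4-(tert-butyldimethylsilyloxy)-2-methylcyclohex-2-en-1-one | CC(C)(C)[Si](C)(C)O[C@@H]1CCC(=O)C(C)=C1 | intermediate
4 | (4R)-4-(tert-butyldimethylsilyloxy)-2,6-dimethylcyclohex-2-en-1-one, C6 epimer mixture | CC(C)(C)[Si](C)(C)O[C@@H]1CC(C)C(=O)C(C)=C1 | intermediate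
5 | methyl isobutyrate | COC(=O)C(C)C | starting material
6 | methyl acrylate | C=CC(=O)OC | starting material
7 | lithium enolate of methyl isobutyrate | [Li+].[O-]C(OC)=C(C)C | intermediate
8 | lithium C9 enolate of the 1,4-adduct (C(CH3)2CO2CH3 on C5, trans to the 6-silyloxy group) | CC(C)(C)[Si](C)(C)O[C@@H]1CC(C)C([O-])=C(C)[C@H]1C(C)(C)C(=O)OC.[Li+] | intermediate
9 | lithium ester enolate of the double Michael adduct (C10 carries CH3 and the acrylate arm, trans to the C5 arm) | CC(C)(C)[Si](C)(C)O[C@@H]1CC(C)C(=O)[C@](C)(CC=C([O-])OC)[C@H]1C(C)(C)C(=O)OC.[Li+] | intermediate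
10 | trans-decalin β-keto ester, enol tautomer drawn: 2-CO2CH3, 3-OH (Δ2), 4,4-(CH3)2, 6-OTBS cis to 5-H, 8-CH3 equatorial, 9-oxo, 10-CH3 trans to 5-H | CC(C)(C)[Si](C)(C)O[C@@H]1C[C@H](C)C(=O)[C@]2(C)CC(C(=O)OC)=C(O)C(C)(C)[C@@H]12 | intermediate
11 | 6-(tert-butyldimethylsilyloxy)-4,4,8,10-tetramethyl-trans-decalin-3,9-dione (stereochemistry as in 10) | CC(C)(C)[Si](C)(C)O[C@@H]1C[C@H](C)C(=O)[C@]2(C)CCC(=O)C(C)(C)[C@@H]12 | intermediate
12 | 3,3-ethylenedioxy 9-ketone of 11 | CC(C)(C)[Si](C)(C)O[C@@H]1C[C@H](C)C(=O)[C@]2(C)CCC3(OCCO3)C(C)(C)[C@@H]12 | intermediate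
13 | 9-trimethylsilyloxy-8-ene (silyl enol ether of 12) | CC(C)(C)[Si](C)(C)O[C@@H]1CC(C)=C(O[Si](C)(C)C)[C@]2(C)CCC3(OCCO3)C(C)(C)[C@@H]12 | intermediate
14 | 3,3-ethylenedioxy-6-(tert-butyldimethylsilyloxy)-4,4,8,10-tetramethyl-trans-decal-7-en-9-one | CC(C)(C)[Si](C)(C)O[C@@H]1C=C(C)C(=O)[C@]2(C)CCC3(OCCO3)C(C)(C)[C@@H]12 | intermediate
15 | 3,3-ethylenedioxy-6-(tert-butyldimethylsilyloxy)drima-7,9(11)-diene | CC(C)(C)[Si](C)(C)O[C@@H]1C=C(C)C(=C)[C@]2(C)CCC3(OCCO3)C(C)(C)[C@@H]12 | intermediate
16 | 11-(9-borabicyclo[3.3.1]nonan-9-yl) alkylborane from 15, 9-H trans to the 10-CH3 | CC(C)(C)[Si](C)(C)O[C@@H]1C=C(C)[C@@H](CB3C4CCCC3CCC4)[C@]2(C)CCC3(OCCO3)C(C)(C)[C@@H]12 | intermediate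
17 | 3,3-ethylenedioxy-6-(tert-butyldimethylsilyloxy)drim-7-en-11-ol, CH2OH cis to the 10-CH3 | CC(C)(C)[Si](C)(C)O[C@@H]1C=C(C)[C@@H](CO)[C@]2(C)CCC3(OCCO3)C(C)(C)[C@@H]12 | intermediate
18 | umbelliferone (7-hydroxycoumarin) | Oc1ccc2ccc(=O)oc2c1 | starting material
19 | 11-(2-oxo-2H-chromen-7-yloxy) ether of 17 | CC(C)(C)[Si](C)(C)O[C@@H]1C=C(C)[C@@H](COc2ccc3ccc(=O)oc3c2)[C@]2(C)CCC3(OCCO3)C(C)(C)[C@@H]12 | intermediate
20 | (5S,6R,9R,10S)-6-hydroxy-11-(2-oxo-2H-chromen-7-yloxy)drim-7-en-3-one | O[C@@H]1C=C(C)[C@@H](COc2ccc3ccc(=O)oc3c2)[C@]2(C)CCC(=O)C(C)(C)[C@@H]12 | intermediate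
21 | (5S,6R,9R,10S)-6-acetoxy-11-(2-oxo-2H-chromen-7-yloxy)drim-7-en-3-one | CC(=O)O[C@@H]1C=C(C)[C@@H](COc2ccc3ccc(=O)oc3c2)[C@]2(C)CCC(=O)C(C)(C)[C@@H]12 | target

**Step count and risks**
Total steps: 12. Longest linear sequence: 12 steps (1 → 21); 5, 6 and 18 enter as bought components.

Most likely to fail:

Step 4. The ester enolate may add 1,2 instead of 1,4. Methyl acrylate may oligomerise before the hindered enolate 8 is consumed. Proton transfer from C8 may stall the Dieckmann closure. Fallback: from 4, a TMSOTf-catalysed Mukaiyama–Michael addition of 1-methoxy-2-methyl-1-(trimethylsilyloxy)propene (CH2Cl2, −78 °C) should give the silyl enol ether F1 with the same anti selectivity. MeLi (THF, 0 °C) would unmask the regiodefined lithium enolate, which would be trapped with phenyl vinyl sulfone, an acceptor that does not polymerise. KOtBu would then close ring A by acylation of the sulfonyl carbanion (C2) on the C3 ester to give the β-keto sulfone F2. Reductive desulfonylation (SmI2, THF/MeOH, −78 °C) returns to the route at 11, so step 5 is not needed.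

Step 8. The titanium carbene may fail to reach the C9 carbonyl between quaternary C10 and the substituted C8, or the reagent may decompose thermally first. Fallback: from 14, a Peterson olefination: the organocerium reagent from TMSCH2Li and CeCl3 (THF, −78 °C), which adds to hindered enolisable ketones, should give the β-hydroxysilane F3, and KH (THF, 25 °C) would eliminate it to rejoin the route at 15.

Step 7. Enolisation of the hindered ketone may be slow, and β-hydride elimination may go towards the methyl group to give the exocyclic isomer. Fallback: from 12, selenenylation of the lithium enolate (LiN(iPr)2, then PhSeBr, THF, −78 °C) to the α-phenylselenyl ketone F4, then oxidation (H2O2, pyridine, CH2Cl2, 0 °C) and selenoxide syn-elimination towards C7, rejoining the route at 14.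

**Further compounds**
F1 | step 4 | trimethylsilyl enol ether of the Mukaiyama–Michael adduct (C9–OTMS, C9=C10) | CC(C)(C)[Si](C)(C)O[C@@H]1CC(C)C(O[Si](C)(C)C)=C(C)[C@H]1C(C)(C)C(=O)OC
F2 | step 4 | 2-(phenylsulfonyl) analogue of 11 (β-keto sulfone, C2 epimers) | CC(C)(C)[Si](C)(C)O[C@@H]1C[C@H](C)C(=O)[C@]2(C)CC(S(=O)(=O)c3ccccc3)C(=O)C(C)(C)[C@@H]12
F3 | step 8 | 9-hydroxy-9-(trimethylsilylmethyl) adduct of 14 (β-hydroxysilane) | CC(C)(C)[Si](C)(C)O[C@@H]1C=C(C)[C@](O)(C[Si](C)(C)C)[C@]2(C)CCC3(OCCO3)C(C)(C)[C@@H]12
F4 | step 7 | 8-(phenylselanyl) derivative of 12 (C8 epimers) | CC(C)(C)[Si](C)(C)O[C@@H]1CC(C)([Se]c3ccccc3)C(=O)[C@]2(C)CCC3(OCCO3)C(C)(C)[C@@H]12
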